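**Plan**

Numbering: C1 to C11 follow the eleven-membered perimeter (C1 ketone, C2=C3 with CH3 on C3, C6 gem-dimethyl, C7 OH, C8 isovalerate, C9 angelate, C10 CH3). C4–C10 and C5–C11 are the cross-ring bonds.
Cuts: first the two esters and the C7/C8 hydroxyls (back to a C7=C8 alkene), then C1=O and the C3 methyl (back to a C2 ketone), then the C10 methyl (back to an acyl group), and last C5–C6 and C9–C10 together.
Enabling feature: in the cyclobutane C4–C5–C11–C10 the 1,3-related carbons C5 and C10 carry both neopentyl bonds of the seven-membered ring, while C4 and C11 are tied by C1–C2–C3. Excising C6–C9 and joining C5 to C10 therefore leaves a bicyclo[1.1.0]butane whose wing carbons are already bridged.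
Forward: the six-membered ring comes from a Birch-type diene. Carbene addition and carbenoid C–H insertion then build the bridged bicyclobutane. Annulation with a four-carbon silyl dienol ether closes the seven-membered ring as the central bond opens to the cyclobutane.
Stereochemistry: the cage fixes C4, C5, C10 and C11 relative to each other, and every intermediate from the bicyclobutane up to the diketone is achiral. A chiral lithium amide tells C3 from C1 and sets the absolute sense. A catalyst-controlled epoxidation sets C9 independently, because the seven-membered ring does not feel the C1/C3 difference. Osmylation anti to O9 sets C7 and C8, and the Z-alkene comes with angelic acid.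

Key step: step 7

Assumption: the sense of induction of the two chiral reagents (steps 13 and 16) on this new skeleton cannot be derived with certainty. In step 13 whichever antipode gives the drawn configuration is meant, and both are available. The antipode named in step 16 is the one expected by analogy, and the other antipode is equally available.

**Step 1**
Reactants: 1 1-methoxycyclohexa-1,4-diene
Product: 2 1,4-dioxaspiro[4.5]dec-7-ene (cyclohex-3-enone ethylene ketal)
Conditions: HOCH2CH2OH, p-TsOH (cat.), CH2Cl2, rt
Reagents that add atoms: ethylene glycol, OCCO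
Why: Acid-catalysed exchange of the enol ether with the diol (ketalisation) locks the ketone oxidation level before the isolated C=C can move into conjugation.

**Step 2**
Reactants: 2 1,4-dioxaspiro[4.5]dec-7-ene
Product: 3 (±)-7,7-dibromospiro[bicyclo[4.1.0]heptane-3,2'-[1,3]dioxolane] (cis-fused)
Conditions: CHBr3, KOt-Bu, pentane, −10 to 0 °C
Reagents that add atoms: bromoform, BrC(Br)Br
Why: Dibromocarbene from α-elimination of the haloform adds stereospecifically ([2+1] cyclopropanation) to the only C=C, giving a cis-fused racemate whose chirality disappears in the next step.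

**Step 3**
Reactants: 3 (±)-7,7-dibromospiro[bicyclo[4.1.0]heptane-3,2'-[1,3]dioxolane]
Product: 5 spiro[1,3-dioxolane-2,4'-tricyclo[4.1.0.0(2,7)]heptane] (bridged bicyclobutane; ketal at C2; mirror-symmetric), via bromolithio carbenoid 4 (not isolated)
Conditions: MeLi, Et2O, −30 to 0 °C
Reagents that add atoms: none
Why: Br/Li exchange and α-elimination give a cyclopropylidene carbenoid that inserts into a neighbouring ring C–H (the bicyclobutane branch of the Doering–Moore–Skattebøl manifold, the allene being impossible in a six-membered ring), and because the CH2 next to the ketal carbon is inductively deactivated, insertion should take the remote CH2 and put the ketal in the middle of the bridge.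

**Step 4**
Reactants: 5 spiro[1,3-dioxolane-2,4'-tricyclo[4.1.0.0(2,7)]heptane]
Product: 7 spiro[1,3-dioxolane-2,4'-tricyclo[4.1.0.0(2,7)]heptane]-1'-carboxylic acid, via bridgehead lithium compound 6 (not isolated)
Conditions: n-BuLi, TMEDA, Et2O, rt; CO2, −78 °C; cold dil. HCl to pH 4
Reagents that add atoms: carbon dioxide, O=C=O
Why: The s-rich bridgehead C–H of a bicyclobutane is lithiated directly, and since the two bridgeheads of 5 are equivalent by symmetry, carboxylation can give only one acid (its carbon becomes the C10 methyl).

**Step 5**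
Reactants: 7 bridged bicyclobutane carboxylic acid
Product: 8 1'-(pyrazol-1-ylcarbonyl)spiro[1,3-dioxolane-2,4'-tricyclo[4.1.0.0(2,7)]heptane]
Conditions: pyrazole, DCC, DMAP (cat.), CH2Cl2, 0 °C to rt
Reagents that add atoms: pyrazole, c1cn[nH]c1
Why: Carbodiimide coupling gives an N-acyl pyrazole, a stronger acceptor than an alkyl ester, and its O,N two-point binding site lets a Lewis acid choose the bicyclobutane over the ketal.

**Step 6**
Reactants: 9 4-methylpent-1-en-3-one
Product: 10 tert-butyl(dimethyl)[(4-methylpenta-1,3-dien-3-yl)oxy]silane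
Conditions: TBSOTf, Et3N, Et2O, 0 °C
Reagents that add atoms: tert-butyldimethylsilyl triflate, CC(C)(C)[Si](C)(C)OS(=O)(=O)C(F)(F)F
Why: Soft enolisation and O-silylation can only involve the isopropyl C–H, so a single 2-silyloxydiene forms with the enol-ether carbon C6 fully substituted.

**Step 7**
Reactants: 8 bridged bicyclobutane acyl pyrazole; 10 silyl dienol ether
Product: 12 mirror-symmetric longipinane tricycle (C7=C8 TBS enol ether; C6 Me2; C10 pyrazol-1-ylcarbonyl; C2 ethylene ketal), via ring-opened zwitterion 11 (not isolated)
Conditions: Sc(OTf)3 (10 mol %), 4 Å MS, CH2Cl2, −20 °C to rt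
Reagents that add atoms: none
Why: Proposed new method: Two-point binding of Sc(OTf)3 to the carbonyl O and pyrazole N of 8 polarises the nearly pure-p central bond C5–C10, the enol-ether carbon C6 of 10 bonds to the free bridgehead C5 as that bond breaks, and zwitterion 11 (scandium enolate at C10, silyl-activated vinyl ketone) closes by conjugate addition of C10 to the terminus C9 with the silyl group staying on O7. The closest known reaction type is the Lewis acid catalysed formal [2σ+4π] annulation of acyl bicyclobutanes with 2-silyloxydienes to bicyclo[4.1.1]octanes, which has not been shown on a bicyclobutane with bridged wing carbons. One ring closes, the seven-membered carbocycle C5–C6–C7–C8–C9–C10 completed by C4 or C11, in a 7-endo-trig Mukaiyama–Michael step, while the cyclobutane C4–C5–C11–C10 is released from the cage. The new stereocentres C5 and C10 are dictated by the cage, since a four-carbon bridge can span them only through the two diaxial bonds anti to C1–C3, and 12 keeps the mirror plane and is achiral. The step needs C6-to-C5 and C9-to-C10 regiochemistry (given by the acceptor on C10 and the single nucleophilic carbon of 10), preference for the acyl group over the ketal (given by the chelate), and bonding at C5 on the convex face, that is with retention instead of the usual rear-side opening; the rear corridor runs under the cage between C1–H, C3–H and the ketal and is closed to a fully substituted carbon, and the strong chelate activation is meant to advance heterolysis far enough for front-side capture. The usual Lewis acid isomerisation of acyl bicyclobutanes to cyclobutenes would create a bridgehead alkene here and should be suppressed.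

**Step 8**
Reactants: 12 tricyclic acyl pyrazole
Product: 13 C10-hydroxymethyl tricycle (C7=C8 TBS enol ether; C2 ketal)
Conditions: NaBH4, THF–EtOH, 0 °C to rt
Reagents that add atoms: none
Why: N-acyl pyrazoles are activated amides that borohydride reduces to primary alcohols, while the enol silane and the ketal are inert to hydride.

**Step 9**
Reactants: 13 C10-hydroxymethyl tricycle
Product: 14 C10-(methanesulfonyloxymethyl) tricycle
Conditions: MsCl, Et3N, CH2Cl2, 0 °C
Reagents that add atoms: methanesulfonyl chloride, CS(=O)(=O)Cl
Why: Sulfonylation of the only hydroxyl group via the sulfene is insensitive to the neopentyl environment.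

**Step 10**
Reactants: 14 neopentyl mesylate
Product: 15 C10-methyl tricycle (C7=C8 TBS enol ether; C2 ketal)
Conditions: LiEt3BH, THF, reflux
Reagents that add atoms: none
Why: SN2 displacement by the most nucleophilic borohydride is chosen because a radical or cation on the C10 CH2 would be cyclobutylcarbinyl and would open or expand the four-membered ring.

**Step 11**
Reactants: 15 C10-methyl TBS enol ether
Product: 16 mirror-symmetric enone ketal (C7 ketone; C8=C9; C2 ketal)
Conditions: Pd(OAc)2 (1.1 equiv), MeCN, rt
Reagents that add atoms: none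
Why: In the Saegusa–Ito oxidation the divalent palladium enolate at C8 can lose β-hydride only from C9, which gives the enone and zerovalent palladium.

**Step 12**
Reactants: 16 enone ketal
Product: 17 mirror-symmetric ene-dione (C2 ketone; C7 ketone; C8=C9)
Conditions: 2 M HCl, THF, rt
Reagents that add atoms: water, O
Why: Acid hydrolysis frees the C2 ketone, and the enone can neither enolise nor migrate because C6 and C10 are quaternary.

**Step 13**
Reactants: 17 ene-dione
Product: 19 (3-methyl) ene-dione (CH3 on C3 drawn on the side of C5–H; the C3 configuration is erased in step 14), via lithium enolate 18 (not isolated)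
Conditions: C2-symmetric bis(1-phenylethyl)amine of the enantiomeric series that gives 19, n-BuLi, LiCl, THF, −78 °C; MeI, −78 to −40 °C
Reagents that add atoms: iodomethane, CI
Why: Enantioselective deprotonation of a mirror-symmetric bridged ketone by a chiral lithium amide (well established for related bicyclic ketones) removes one of the enantiotopic C1/C3 protons, the only acidic ones in 17, and methylation of the enolate fixes the absolute sense of the whole cage.

**Step 14**
Reactants: 19 3-methyl ene-dione
Product: 20 C2 enol triflate (C2=C3 bearing CH3 on C3; C7 enone)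
Conditions: Tf2O, 2,6-di-tert-butyl-4-methylpyridine, CH2Cl2, 0 °C to rt
Reagents that add atoms: trifluoromethanesulfonic anhydride, O=S(=O)(OS(=O)(=O)C(F)(F)F)C(F)(F)F
Why: O-triflation under equilibrating conditions with a non-nucleophilic pyridine goes through the more substituted enol, so the C3 stereocentre is erased but the C1/C3 distinction is kept.

**Step 15**
Reactants: 20 enol triflate
Product: 21 dienone (C2=C3–CH3; C7 ketone; C8=C9)
Conditions: Pd(OAc)2 (cat.), PPh3, HCO2H, n-Bu3N, DMF, 60 °C
Reagents that add atoms: none
Why: Oxidative addition of zerovalent palladium to the vinyl triflate, formate decarboxylation and reductive elimination replace OTf by H without moving the alkene.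

**Step 16**
Reactants: 21 dienone
Product: 22 8,9-epoxy ketone (epoxide on the face of the seven-membered ring that lies on the C11/C1 side)
Conditions: 9-amino-9-deoxy-epi-quinine (10 mol %), CF3CO2H (20 mol %), 50 % aq. H2O2, dioxane, 35 °C
Reagents that add atoms: hydrogen peroxide, OO
Why: Iminium-catalysed asymmetric Weitz–Scheffer epoxidation of a cyclic enone lets the catalyst select the face, which is needed because the two faces of C8=C9 differ only through the remote C1/C3 pattern, and any minor enantiomer carried from step 13 becomes a separable diastereomer here.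

**Step 17**
Reactants: 22 epoxy ketone
Product: 24 allylic alcohol (C9–OH; C7=C8; C2=C3–CH3), via epoxy hydrazone 23 (not isolated)
Conditions: N2H4·H2O, AcOH, MeOH, 0 °C to rt, Ar
Reagents that add atoms: none
Why: In the Wharton transposition the hydrazone opens the epoxide and loses N2, so the C9–O bond is never broken and the configuration set in step 16 is retained.

**Step 18**
Reactants: 24 allylic alcohol; 25 angelic acid
Product: 27 C9 angelate, via mixed anhydride 26 (not isolated)
Conditions: 25, 2,4,6-trichlorobenzoyl chloride, Et3N, toluene, rt; then 24, 80 °C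
Reagents that add atoms: none
Why: Yamaguchi-type mixed-anhydride acylation without a nucleophilic catalyst esterifies hindered secondary alcohols without Z-to-E isomerisation of the angeloyl group.

**Step 19**
Reactants: 27 C9 angelate
Product: 28 C9 angelate enone (C1 ketone; C2=C3–CH3; C7=C8)
Conditions: CrO3, 3,5-dimethylpyrazole, CH2Cl2, −20 °C
Reagents that add atoms: chromium trioxide, O=[Cr](=O)=O
Why: Hexavalent chromium–pyrazole allylic oxidation attacks the ring CH2 next to the electron-rich trisubstituted alkene (the pinene-to-verbenone pattern), while C9–H carries an acyloxy group and the angelate alkene is electron-poor.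

**Step 20**
Reactants: 28 angelate enone
Product: 29 7,8-diol (O7 and O8 cis to each other and trans to O9)
Conditions: OsO4 (cat.), NMO, acetone–H2O, 0 °C
Reagents that add atoms: N-methylmorpholine N-oxide, C[N+]1([O-])CCOCC1; water, O
Why: Upjohn dihydroxylation takes the only non-conjugated alkene and adds suprafacially on the face anti to the allylic acyloxy group at C9, which sets C7 and C8 together.

**Step 21**
Reactants: 29 7,8-diol; 30 isovaleric anhydride
Product: 31 target, CNP0251293.1
Conditions: 30 (1.1 equiv), DMAP (cat.), 2,4,6-collidine, CH2Cl2, −20 to 0 °C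
Reagents that add atoms: none
Why: Steglich-type acylation should select O8, because the C7 hydroxyl is neopentyl beside the C6 gem-dimethyl group.

**Compound list**

1 | 1-methoxycyclohexa-1,4-diene | COC1=CCC=CC1 | starting material
2 | 1,4-dioxaspiro[4.5]dec-7-ene | C1=CCC2(CC1)OCCO2 | intermediate
3 | (±)-7,7-dibromospiro[bicyclo[4.1.0]heptane-3,2'-[1,3]dioxolane], one enantiomer drawn | BrC1(Br)[C@H]2CC3(OCCO3)CC[C@@H]12 | intermediate
4 | 7-bromo-7-lithio carbenoid of 3 (not isolated) | [Li]C1(Br)[C@H]2CC3(OCCO3)CC[C@@H]12 | intermediate
5 | spiro[1,3-dioxolane-2,4'-tricyclo[4.1.0.0(2,7)]heptane] | [C@H]12[C@@H]3CC4(C[C@H]1[C@H]23)OCCO4 | intermediate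
6 | 1'-lithio derivative of 5 (not isolated) | [Li][C@]12[C@@H]3CC4(C[C@H]1[C@H]23)OCCO4 | intermediate
7 | 1'-carboxylic acid of 5 | OC(=O)[C@]12[C@@H]3CC4(C[C@H]1[C@H]23)OCCO4 | intermediate
8 | 1'-(pyrazol-1-ylcarbonyl) derivative of 5 (key-step precursor) | O=C(n1cccn1)[C@]12[C@@H]3CC4(C[C@H]1[C@H]23)OCCO4 | intermediate
9 | 4-methylpent-1-en-3-one | C=CC(=O)C(C)C | starting material
10 | 4-methyl-3-(tert-butyldimethylsilyloxy)penta-1,3-diene (key-step precursor) | C=CC(O[Si](C)(C)C(C)(C)C)=C(C)C | intermediate
11 | ring-opened zwitterion, drawn without scandium (not isolated) | C=CC(=[O+][Si](C)(C)C(C)(C)C)C(C)(C)[C@@H]2[C@H]3CC4(OCCO4)C[C@@H]2C3=C([O-])n1cccn1 | intermediate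
12 | tricycle: C7=C8 TBS enol ether, C10 pyrazol-1-ylcarbonyl, C2 ketal (key-step product, achiral) | C1C=C(O[Si](C)(C)C(C)(C)C)C(C)(C)[C@@H]2[C@H]3CC4(OCCO4)C[C@@H]2[C@@]13C(=O)n1cccn1 | intermediate
13 | C10-hydroxymethyl tricycle | C1C=C(O[Si](C)(C)C(C)(C)C)C(C)(C)[C@@H]2[C@H]3CC4(OCCO4)C[C@@H]2[C@@]13CO | intermediate
14 | C10-mesyloxymethyl tricycle | C1C=C(O[Si](C)(C)C(C)(C)C)C(C)(C)[C@@H]2[C@H]3CC4(OCCO4)C[C@@H]2[C@@]13COS(C)(=O)=O | intermediate
15 | C10-methyl tricycle | C1C=C(O[Si](C)(C)C(C)(C)C)C(C)(C)[C@@H]2[C@H]3CC4(OCCO4)C[C@@H]2[C@@]13C | intermediate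
16 | enone ketal | C1=CC(=O)C(C)(C)[C@@H]2[C@H]3CC4(OCCO4)C[C@@H]2[C@@]13C | intermediate
17 | ene-dione (achiral) | C1=CC(=O)C(C)(C)[C@@H]2[C@H]3CC(=O)C[C@@H]2[C@@]13C | intermediate
18 | lithium C2=C3 enolate (not isolated) | C1=CC(=O)C(C)(C)[C@@H]2[C@H]3CC([O-])=C[C@@H]2[C@@]13C.[Li+] | intermediate
19 | 3-methyl ene-dione | C1=CC(=O)C(C)(C)[C@@H]2[C@H]3CC(=O)[C@@H](C)[C@@H]2[C@@]13C | intermediate
20 | C2 enol triflate | C1=CC(=O)C(C)(C)[C@@H]2[C@H]3CC(OS(=O)(=O)C(F)(F)F)=C(C)[C@@H]2[C@@]13C | intermediate
21 | dienone | C1=CC(=O)C(C)(C)[C@@H]2[C@H]3CC=C(C)[C@@H]2[C@@]13C | intermediate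
22 | 8,9-epoxy-7-ketone | [C@H]14O[C@@H]4C(=O)C(C)(C)[C@@H]2[C@H]3CC=C(C)[C@@H]2[C@@]13C | intermediate
23 | epoxy hydrazone (not isolated) | [C@H]14O[C@@H]4C(=NN)C(C)(C)[C@@H]2[C@H]3CC=C(C)[C@@H]2[C@@]13C | intermediate
24 | 9-hydroxy-2,7-diene | O[C@@H]1C=CC(C)(C)[C@@H]2[C@H]3CC=C(C)[C@@H]2[C@@]13C | intermediate
25 | angelic acid, (Z)-2-methylbut-2-enoic acid | C/C=C(/C)C(=O)O | starting material
26 | angelic 2,4,6-trichlorobenzoic anhydride (not isolated) | C/C=C(/C)C(=O)OC(=O)c1c(Cl)cc(Cl)cc1Cl | intermediate
27 | C9 angelate | C/C=C(/C)C(=O)O[C@@H]1C=CC(C)(C)[C@@H]2[C@H]3CC=C(C)[C@@H]2[C@@]13C | intermediate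
28 | C9 angelate, C1 enone | C/C=C(/C)C(=O)O[C@@H]1C=CC(C)(C)[C@@H]2[C@H]3C(=O)C=C(C)[C@@H]2[C@@]13C | intermediate
29 | 7,8-diol | C/C=C(/C)C(=O)O[C@@H]1[C@@H](O)[C@@H](O)C(C)(C)[C@@H]2[C@H]3C(=O)C=C(C)[C@@H]2[C@@]13C | intermediate
30 | isovaleric anhydride | CC(C)CC(=O)OC(=O)CC(C)C | starting material
31 | CNP0251293.1 | C/C=C(/C)C(=O)O[C@@H]1[C@@H](OC(=O)CC(C)C)[C@@H](O)C(C)(C)[C@@H]2[C@H]3C(=O)C=C(C)[C@@H]2[C@@]13C | target

**Step count**

Total steps: 21. Longest linear sequence: 20 (steps 1 to 5 and 7 to 21).

**Steps most likely to fail**

1. **Step 7.** The enol ether may fail to engage the convex face of the central bond. Openings of bicyclobutanes normally run from the rear, and here the rear is closed. The bicyclobutane could then be consumed by Lewis acid rearrangement or by participation of a ketal oxygen. Alternatively, the open intermediate could lose its silyl group before the second bond forms.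

   The fallback makes the same two bonds one at a time by known reactions, through a planar cation at C5. It sets out from 8 and returns at 12.
   - Radical-chain addition of thiophenol (AIBN, benzene, 70 °C) is known on this tricycle to deliver sulfur to the free bridgehead from the rear. It should give the 5-phenylthio bicyclo[3.1.1]heptane F1.
   - N-chlorosuccinimide converts it into the α-chloro sulfide F2.
   - ZnBr2 ionises F2 to a thionium ion at C5. Its lower face is shielded by the C1–C3 bridge, so 10 alkylates it from above (phenylthioalkylation of a silyl enol ether) to give the vinyl ketone F3.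
   - DBU closes C9–C10 by intramolecular Michael addition of the acyl pyrazole enolate and gives the keto sulfide F4.
   - Raney Ni removes sulfur and gives the saturated ketone F5.
   - TBSOTf/Et3N can enolise F5 only towards C8 and regenerates 12.

2. **Step 16.** Iminium formation at the neopentyl C7 carbonyl may be too slow. Uncatalysed peroxide addition would then take over and facial selectivity would be lost.

   The fallback sets C9 by reagent-controlled carbonyl reduction instead. It sets out from 21 and returns at 24.
   - Alkaline H2O2 gives 22 together with its face isomer, the epimeric epoxy ketone F6.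
   - Wharton transposition of the mixture gives 24 together with the 9-epi allylic alcohol F7.
   - Dess–Martin oxidation converges both onto the transposed dienone F8.
   - Corey–Bakshi–Shibata reduction (2-methyl-CBS-oxazaborolidine, BH3·SMe2) of F8 delivers 24.

3. **Step 10.** Hydride displacement at the neopentyl carbon may be outrun by S–O cleavage back to the alcohol, or by ionisation with expansion of the cyclobutane.

   The fallback removes the oxygen through a hydrazone. It sets out from 13 and returns at 15.
   - Dess–Martin oxidation gives the C10 aldehyde F9.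
   - Tosylhydrazide in THF gives the tosylhydrazone F10.
   - Caglioti-type reduction (catecholborane, then NaOAc·3H2O) gives 15 with loss of sulfinate and nitrogen.

**Further compounds**

F1 | step 7 | 5-phenylthio bicyclo[3.1.1]heptane (S syn to the C1–C3 bridge, C10–H, C10 pyrazol-1-ylcarbonyl, C2 ketal) | c1ccccc1S[C@H]2[C@H]3CC4(OCCO4)C[C@@H]2[C@@H]3C(=O)n1cccn1
F2 | step 7 | 5-chloro-5-phenylthio derivative | c1ccccc1S[C@@]2(Cl)[C@H]3CC4(OCCO4)C[C@@H]2[C@@H]3C(=O)n1cccn1
F3 | step 7 | C5-alkylated vinyl ketone (C6 anti to the bridge, SPh syn) | C=CC(=O)C(C)(C)[C@]2(Sc1ccccc1)[C@H]3CC4(OCCO4)C[C@@H]2[C@@H]3C(=O)n1cccn1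
F4 | step 7 | tricyclic C7 ketone with C5–SPh | C1CC(=O)C(C)(C)[C@]2(Sc5ccccc5)[C@H]3CC4(OCCO4)C[C@@H]2[C@@]13C(=O)n1cccn1
F5 | step 7 | tricyclic C7 ketone | C1CC(=O)C(C)(C)[C@@H]2[C@H]3CC4(OCCO4)C[C@@H]2[C@@]13C(=O)n1cccn1
F6 | step 16 | 8,9-epoxy ketone, epoxide on the C4/C3 side | [C@@H]14O[C@H]4C(=O)C(C)(C)[C@@H]2[C@H]3CC=C(C)[C@@H]2[C@@]13C
F7 | step 16 | 9-epi allylic alcohol | O[C@H]1C=CC(C)(C)[C@@H]2[C@H]3CC=C(C)[C@@H]2[C@@]13C
F8 | step 16 | transposed dienone (C9 ketone, C7=C8) | O=C1C=CC(C)(C)[C@@H]2[C@H]3CC=C(C)[C@@H]2[C@@]13C
F9 | step 10 | C10 carbaldehyde | C1C=C(O[Si](C)(C)C(C)(C)C)C(C)(C)[C@@H]2[C@H]3CC4(OCCO4)C[C@@H]2[C@@]13C=O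
F10 | step 10 | C10 carbaldehyde tosylhydrazone | C1C=C(O[Si](C)(C)C(C)(C)C)C(C)(C)[C@@H]2[C@H]3CC4(OCCO4)C[C@@H]2[C@@]13/C=N/NS(=O)(=O)c1ccc(C)cc1
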